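**Retrosynthetic overview** (ring A = benzo ring, ring B = dihydrofuran ring O1/C2/C3/C3a/C7a, ring C = 4-hydroxy-3-methoxyphenyl ring)
- The anti (1R,2S) diol on C5 of ring A is cut back to the C5 bromide and O-benzyl (S)-lactic N-methoxy-N-methylamide: aryllithium acylation, chelation-controlled reduction, then hydrogenolysis of both benzyl ethers.
- The strategy rests on the C3 methyl group and the C2–O1 bond sitting on adjacent carbons between C3a of ring A and ring C. This is the pattern left when the CH2–C(ring C) bond of a trans-1,2-diarylcyclopropane is cleaved by a proton and the cation is caught by the ortho phenol of ring A. Ring B is therefore disconnected at O1–C2 and at one C–H bond of the C3 methyl group.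
- The cyclopropane is cut into the ring C styrene and the ring A aryldiazomethane (from the MOM-protected bromosalicylaldehyde tosylhydrazone). Cobalt metalloradical cyclopropanation joins them and fixes the future C3.
- Order of ring formation: cyclopropane (step 4), then ring B by strain-release opening of that cyclopropane (step 6). Rings A and C are bought as the two aldehydes.

Key step: step 6

Assumption: the sense of induction of the cobalt porphyrin catalyst on this substrate pair is not known beforehand; the ligand antipode that gives the (R) configuration at the ring A-bearing cyclopropane carbon is taken as chosen, and is to be verified on the first batch.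

**Step 1**
Reactants: 1 5-bromo-2-hydroxy-3-methoxybenzaldehyde
Product: 2 5-bromo-3-methoxy-2-(methoxymethoxy)benzaldehyde
Conditions: MOMCl, i-Pr2NEt, CH2Cl2, 0 °C → rt
Reagents that add atoms: chloromethyl methyl ether (MOMCl), COCCl
Why: Williamson-type O-alkylation of the phenol gives the MOM acetal, chosen over a silyl ether because it should withstand the carbonate/methanol medium of step 4 and come off later under mild acid.

**Step 2**
Reactants: 2 5-bromo-3-methoxy-2-(methoxymethoxy)benzaldehyde
Product: 3 N'-{(E)-[5-bromo-3-methoxy-2-(methoxymethoxy)phenyl]methylidene}-4-methylbenzenesulfonohydrazide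
Conditions: TsNHNH2, MeOH, rt
Reagents that add atoms: 4-methylbenzenesulfonohydrazide (TsNHNH2), Cc1ccc(cc1)S(=O)(=O)NN
Why: Hydrazone condensation in neutral methanol leaves the acetal intact and gives the crystalline Bamford–Stevens precursor of the diazoalkane.

**Step 3**
Reactants: 4 4-(benzyloxy)-3-methoxybenzaldehyde
Product: 5 1-(benzyloxy)-4-ethenyl-2-methoxybenzene
Conditions: Ph3PCH3Br, KOtBu, THF, 0 °C → rt
Reagents that add atoms: methyltriphenylphosphonium bromide, C[P+](c1ccccc1)(c1ccccc1)c1ccccc1.[Br-]
Why: Wittig methylenation with the non-stabilised ylide converts the aldehyde into the styrene, and the benzyl ether is inert to the base.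

**Step 4**
Reactants: 3 N'-{(E)-[5-bromo-3-methoxy-2-(methoxymethoxy)phenyl]methylidene}-4-methylbenzenesulfonohydrazide; 5 1-(benzyloxy)-4-ethenyl-2-methoxybenzene
Product: 7 5-bromo-1-{(1R,2R)-2-[4-(benzyloxy)-3-methoxyphenyl]cyclopropyl}-3-methoxy-2-(methoxymethoxy)benzene, via diazoalkane 6 (not isolated)
Conditions: Co(Por*) (2–5 mol %; Por* = D2-symmetric chiral amidoporphyrin 3,5-DitBu-Xu(2'-Naph)Phyrin, divalent cobalt), Cs2CO3, MeOH, 40 °C; 5 in excess
Reagents that add atoms: none
Why: Bamford–Stevens release of the ortho-alkoxy aryldiazomethane 6 feeds a cobalt metalloradical cyclopropanation (α-cobalt benzyl radical adds to the styrene CH2, then 3-exo-tet radical closure); the hydrogen-bonding chiral pocket of the amidoporphyrin should set the carbene carbon as (R) and deliver the trans (1R,2R) ring.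

**Step 5**
Reactants: 7 5-bromo-1-{(1R,2R)-2-[4-(benzyloxy)-3-methoxyphenyl]cyclopropyl}-3-methoxy-2-(methoxymethoxy)benzene
Product: 8 2-{(1R,2R)-2-[4-(benzyloxy)-3-methoxyphenyl]cyclopropyl}-4-bromo-6-methoxyphenol
Conditions: p-TsOH·H2O (0.2 equiv), MeOH/THF, 40 °C
Reagents that add atoms: none
Why: Acid-catalysed transacetalisation removes the MOM group as dimethoxymethane under conditions expected to be far milder than those that protonate the cyclopropane, so both stereocentres and the benzyl ether should be untouched.

**Step 6**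
Reactants: 8 2-{(1R,2R)-2-[4-(benzyloxy)-3-methoxyphenyl]cyclopropyl}-4-bromo-6-methoxyphenol
Product: 10 (2S,3S)-2-[4-(benzyloxy)-3-methoxyphenyl]-5-bromo-7-methoxy-3-methyl-2,3-dihydro-1-benzofuran, via benzylic cation 9 (not isolated)
Conditions: CF3SO3H (5 mol %), (CF3)2CHOH/CH2Cl2 2:1 (cosolvent keeps the medium liquid), −10 °C, dilute; Et3N quench
Reagents that add atoms: none
Why: Proposed new method: triflic acid, strengthened by the hydrogen-bond network of (CF3)2CHOH, protonates the unsubstituted cyclopropane CH2 (Markovnikov sense) while the CH2–C(ring C) bond breaks, so the strain is released into the 4-benzyloxy-3-methoxybenzylic cation 9 and the ring A-bearing carbon, none of whose bonds is broken, becomes C3 (S) carrying the new methyl group. The closest known reaction type is the intermolecular Brønsted-acid ring-opening hydroarylation and hydroalkoxylation of electron-rich arylcyclopropanes in fluorinated alcohols; intramolecular phenol capture on a 1,2-diarylcyclopropane is not established. Ring B, the only ring formed, closes by 5-exo-trig attack of the ortho phenol oxygen on the trigonal cation, making the O1–C2 bond. C2 is controlled by C3: the oxygen should add to the face that puts ring C anti to the C3 methyl group, and because the doubly activated C2–O1 bond can re-ionise under the acid, any cis-dihydrobenzofuran should drain to the trans (2S,3S) product. The step needs cleavage of CH2–C(ring C) rather than CH2–C(ring A) or the aryl-flanked C–C bond: the para-benzyloxy donor, set against the bromine-deactivated ring A, decides where the charge goes, and the CH2 corner is the least hindered site for the proton. Low temperature, low acid loading and a prompt base quench are needed so that ring closure outruns elimination to the α-methylstilbene, which would erase C3.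

**Step 7**
Reactants: 11 ethyl (2S)-2-hydroxypropanoate (ethyl (S)-lactate)
Product: 12 ethyl (2S)-2-(benzyloxy)propanoate
Conditions: benzyl 2,2,2-trichloroacetimidate, CF3SO3H (cat.), cyclohexane/CH2Cl2, rt
Reagents that add atoms: benzyl 2,2,2-trichloroacetimidate, N=C(OCc1ccccc1)C(Cl)(Cl)Cl
Why: Acid-catalysed trichloroacetimidate O-benzylation avoids base, so the lactate stereocentre should be kept.

**Step 8**
Reactants: 12 ethyl (2S)-2-(benzyloxy)propanoate
Product: 13 (2S)-2-(benzyloxy)-N-methoxy-N-methylpropanamide
Conditions: MeNH(OMe)·HCl, i-PrMgCl, THF, −20 °C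
Reagents that add atoms: N,O-dimethylhydroxylamine hydrochloride, CNOC.Cl
Why: Weinreb amide formation by aminolysis of the ester with the magnesium amide at low temperature is fast relative to enolisation, so the (S) centre should be retained.

**Step 9**
Reactants: 10 (2S,3S)-2-[4-(benzyloxy)-3-methoxyphenyl]-5-bromo-7-methoxy-3-methyl-2,3-dihydro-1-benzofuran; 13 (2S)-2-(benzyloxy)-N-methoxy-N-methylpropanamide
Product: 16 (2S)-2-(benzyloxy)-1-{(2S,3S)-2-[4-(benzyloxy)-3-methoxyphenyl]-7-methoxy-3-methyl-2,3-dihydro-1-benzofuran-5-yl}propan-1-one, via aryllithium 14 (not isolated), via lithium hemiaminal 15 (not isolated)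
Conditions: n-BuLi, THF, −78 °C; then 13, −78 → −20 °C; aq. NH4Cl
Reagents that add atoms: none
Why: Bromine–lithium exchange followed by Weinreb ketone synthesis stops at the chelated adduct 15, so no over-addition is expected, and at −78 °C neither the lactate centre nor C2/C3 should be deprotonated.

**Step 10**
Reactants: 16 (2S)-2-(benzyloxy)-1-{(2S,3S)-2-[4-(benzyloxy)-3-methoxyphenyl]-7-methoxy-3-methyl-2,3-dihydro-1-benzofuran-5-yl}propan-1-one
Product: 17 (1R,2S)-2-(benzyloxy)-1-{(2S,3S)-2-[4-(benzyloxy)-3-methoxyphenyl]-7-methoxy-3-methyl-2,3-dihydro-1-benzofuran-5-yl}propan-1-ol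
Conditions: Zn(BH4)2, Et2O/CH2Cl2, −30 → 0 °C; aq. NH4Cl
Reagents that add atoms: none
Why: Chelation-controlled (Cram-chelate) hydride reduction: zinc bridges the ketone and benzyloxy oxygens in a five-membered chelate and hydride enters from the face of the small hydrogen on the (S) α-carbon, which should give the (1R) carbinol, i.e. the anti (1R,2S) arrangement.

**Step 11**
Reactants: 17 (1R,2S)-2-(benzyloxy)-1-{(2S,3S)-2-[4-(benzyloxy)-3-methoxyphenyl]-7-methoxy-3-methyl-2,3-dihydro-1-benzofuran-5-yl}propan-1-ol
Product: 18 (1R,2S)-1-[(2S,3S)-2-(4-hydroxy-3-methoxyphenyl)-7-methoxy-3-methyl-2,3-dihydro-1-benzofuran-5-yl]propane-1,2-diol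
Conditions: H2 (1 atm), Pd(OH)2/C, EtOAc/EtOH, rt, monitored closely
Reagents that add atoms: none
Why: Catalytic hydrogenolysis under neutral conditions should cleave the aryl and alkyl benzyl ethers faster than the secondary cyclic C2–O1 benzylic ether or the benzylic carbinol, and no stereocentre is involved.

**Compound list**
1 | 5-bromo-2-hydroxy-3-methoxybenzaldehyde | COc1cc(Br)cc(C=O)c1O | starting material
2 | 5-bromo-3-methoxy-2-(methoxymethoxy)benzaldehyde | COCOc1c(OC)cc(Br)cc1C=O | intermediate
3 | N'-{(E)-[5-bromo-3-methoxy-2-(methoxymethoxy)phenyl]methylidene}-4-methylbenzenesulfonohydrazide | COCOc1c(OC)cc(Br)cc1/C=N/NS(=O)(=O)c1ccc(C)cc1 | intermediate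
4 | 4-(benzyloxy)-3-methoxybenzaldehyde | COc1cc(C=O)ccc1OCc1ccccc1 | starting material
5 | 1-(benzyloxy)-4-ethenyl-2-methoxybenzene | C=Cc1ccc(OCc2ccccc2)c(OC)c1 | intermediate
6 | 5-bromo-1-(diazomethyl)-3-methoxy-2-(methoxymethoxy)benzene | COCOc1c(OC)cc(Br)cc1C=[N+]=[N-] | intermediate
7 | 5-bromo-1-{(1R,2R)-2-[4-(benzyloxy)-3-methoxyphenyl]cyclopropyl}-3-methoxy-2-(methoxymethoxy)benzene | COCOc1c(OC)cc(Br)cc1[C@@H]1C[C@H]1c1ccc(OCc2ccccc2)c(OC)c1 | intermediate
8 | 2-{(1R,2R)-2-[4-(benzyloxy)-3-methoxyphenyl]cyclopropyl}-4-bromo-6-methoxyphenol | Oc1c(OC)cc(Br)cc1[C@@H]1C[C@H]1c1ccc(OCc2ccccc2)c(OC)c1 | intermediate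
9 | (2R)-1-[4-(benzyloxy)-3-methoxyphenyl]-2-(5-bromo-2-hydroxy-3-methoxyphenyl)propan-1-ylium | C[C@@H](c1cc(Br)cc(OC)c1O)[CH+]c1ccc(OCc2ccccc2)c(OC)c1 | intermediate
10 | (2S,3S)-2-[4-(benzyloxy)-3-methoxyphenyl]-5-bromo-7-methoxy-3-methyl-2,3-dihydro-1-benzofuran | COc1cc([C@H]2Oc3c(OC)cc(Br)cc3[C@@H]2C)ccc1OCc1ccccc1 | intermediate
11 | ethyl (2S)-2-hydroxypropanoate | CCOC(=O)[C@H](C)O | starting material
12 | ethyl (2S)-2-(benzyloxy)propanoate | CCOC(=O)[C@H](C)OCc1ccccc1 | intermediate
13 | (2S)-2-(benzyloxy)-N-methoxy-N-methylpropanamide | CON(C)C(=O)[C@H](C)OCc1ccccc1 | intermediate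
14 | [(2S,3S)-2-[4-(benzyloxy)-3-methoxyphenyl]-7-methoxy-3-methyl-2,3-dihydro-1-benzofuran-5-yl]lithium | COc1cc([C@H]2Oc3c(OC)cc([Li])cc3[C@@H]2C)ccc1OCc1ccccc1 | intermediate
15 | lithium (2S)-2-(benzyloxy)-1-{(2S,3S)-2-[4-(benzyloxy)-3-methoxyphenyl]-7-methoxy-3-methyl-2,3-dihydro-1-benzofuran-5-yl}-1-[methoxy(methyl)amino]propan-1-olate (either configuration at C1) | COc1cc([C@H]2Oc3c(OC)cc(C(O[Li])(N(C)OC)[C@H](C)OCc4ccccc4)cc3[C@@H]2C)ccc1OCc1ccccc1 | intermediate
16 | (2S)-2-(benzyloxy)-1-{(2S,3S)-2-[4-(benzyloxy)-3-methoxyphenyl]-7-methoxy-3-methyl-2,3-dihydro-1-benzofuran-5-yl}propan-1-one | COc1cc([C@H]2Oc3c(OC)cc(C(=O)[C@H](C)OCc4ccccc4)cc3[C@@H]2C)ccc1OCc1ccccc1 | intermediate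
17 | (1R,2S)-2-(benzyloxy)-1-{(2S,3S)-2-[4-(benzyloxy)-3-methoxyphenyl]-7-methoxy-3-methyl-2,3-dihydro-1-benzofuran-5-yl}propan-1-ol | COc1cc([C@H]2Oc3c(OC)cc([C@@H](O)[C@H](C)OCc4ccccc4)cc3[C@@H]2C)ccc1OCc1ccccc1 | intermediate
18 | (1R,2S)-1-[(2S,3S)-2-(4-hydroxy-3-methoxyphenyl)-7-methoxy-3-methyl-2,3-dihydro-1-benzofuran-5-yl]propane-1,2-diol | COc1cc([C@H]2Oc3c(OC)cc([C@@H](O)[C@H](C)O)cc3[C@@H]2C)ccc1O | target

**Step count**
Total: 11 steps. Longest linear sequence: 8 steps (steps 1, 2, 4, 5, 6, 9, 10, 11).

**Steps most likely to fail**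

1. Step 6 (proposed new method). Three processes may defeat it.
   - The proton may be delivered to the ring A-bearing carbon, cleaving the aryl-flanked C–C bond; the homologous cation would then close a six-membered ring and no methyl group would form.
   - The cation may lose the C3 proton and be re-protonated, eroding the configuration at C3.
   - The acid may transfer the benzyl group of ring C.

   Fallback with known chemistry, setting out from 8: the ring is opened by solvomercuration and reductive demercuration instead of protonolysis. Hg(OAc)2 (mercury diacetate, divalent mercury) in CH2Cl2 at 0 °C is a bulky electrophile of the kind known to attack the least substituted cyclopropane carbon. The benzylic cation so released is caught by the ortho phenol without strong protic acid and should give acetato{[(2S,3S)-2-[4-(benzyloxy)-3-methoxyphenyl]-5-bromo-7-methoxy-2,3-dihydro-1-benzofuran-3-yl]methyl}mercury F1. Reduction of F1 with NaBH4 in THF/aq. NaOH at 0 °C turns the CH2Hg group into the C3 methyl group and comes back to the route at 10. A brief mild-acid equilibration would correct any cis isomer at C2.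

2. Step 4. The electron-rich, ortho-substituted diazoalkane may be consumed by azine or carbene-dimer formation before the cobalt catalyst takes it up, or facial control at the carbene carbon may be poor.

   Fallback, setting out from 2 and 4: the roles of the partners are exchanged, so that the ring A-bearing stereocentre is fixed by the face of an alkene and not of the carbene. Aldehyde 2 is methylenated (Ph3PCH3Br, KOtBu, THF) to 5-bromo-1-ethenyl-3-methoxy-2-(methoxymethoxy)benzene F2. Aldehyde 4 is condensed with TsNHNH2 in MeOH to N'-{(E)-[4-(benzyloxy)-3-methoxyphenyl]methylidene}-4-methylbenzenesulfonohydrazide F3. Under Cs2CO3/MeOH, F3 releases 1-(benzyloxy)-4-(diazomethyl)-2-methoxybenzene F4, which Co(Por*) of the matching antipode adds to F2. The route is rejoined at 7.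

3. Step 11. During the slow removal of the secondary alkyl benzyl ether, over-reduction may occur: hydrogenolysis of the electron-rich benzylic carbinol C–O bond or of the C2–O1 benzylic ether of ring B.

   Fallback, setting out from 16: the order of deprotection and reduction is reversed, so that the benzylic carbinol never meets the palladium catalyst. Hydrogenolysis of 16 (H2, Pd(OH)2/C, EtOAc, rt) should give (2S)-2-hydroxy-1-[(2S,3S)-2-(4-hydroxy-3-methoxyphenyl)-7-methoxy-3-methyl-2,3-dihydro-1-benzofuran-5-yl]propan-1-one F5. Excess Zn(BH4)2 in Et2O/THF at −20 °C then reduces F5 through the zinc chelate of the free α-hydroxyl group, a known anti-selective reduction of α-hydroxy ketones, and the route is rejoined at 18.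

**Further compounds**
F1 | step 6 | acetato{[(2S,3S)-2-[4-(benzyloxy)-3-methoxyphenyl]-5-bromo-7-methoxy-2,3-dihydro-1-benzofuran-3-yl]methyl}mercury | COc1cc([C@H]2Oc3c(OC)cc(Br)cc3[C@@H]2C[Hg]OC(C)=O)ccc1OCc1ccccc1
F2 | step 4 | 5-bromo-1-ethenyl-3-methoxy-2-(methoxymethoxy)benzene | C=Cc1cc(Br)cc(OC)c1OCOC
F3 | step 4 | N'-{(E)-[4-(benzyloxy)-3-methoxyphenyl]methylidene}-4-methylbenzenesulfonohydrazide | COc1cc(/C=N/NS(=O)(=O)c2ccc(C)cc2)ccc1OCc1ccccc1
F4 | step 4 | 1-(benzyloxy)-4-(diazomethyl)-2-methoxybenzene | COc1cc(C=[N+]=[N-])ccc1OCc1ccccc1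
F5 | step 11 | (2S)-2-hydroxy-1-[(2S,3S)-2-(4-hydroxy-3-methoxyphenyl)-7-methoxy-3-methyl-2,3-dihydro-1-benzofuran-5-yl]propan-1-one | COc1cc([C@H]2Oc3c(OC)cc(C(=O)[C@H](C)O)cc3[C@@H]2C)ccc1O
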